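**Plan**

- Cuts, in retrosynthetic order: C10=C1 (ring-closing metathesis, last step); C2=C3 (Z-selective olefination of a C3 aldehyde); the C4–O–C5 oxirane (hydroxyl-directed epoxidation); O–C6 and C7–C11 together (one palladium annulation); C5–C6 (Heck); C8–C9 (alkoxyallylboration); the esters on O8 and O9.
- Enabling feature: the C4–C5 oxirane lies next to the lactone carbinol C6, so C4–C7 is an epoxidised (E,E)-1,3-diene. The five-membered lactone ring (O, C6, C7, C11, C12) with its C13 methylene is then the adduct of 2-bromoacrylic acid across C6=C7 through a π-allyl palladium on C4–C6, and the spared C4=C5 bond becomes the oxirane.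
- Forward order: acyclic C7–C10/C14 arm (C8/C9 diad, then acrylate) → C3–C7 diene → lactone ring (key step) → O8 ester → oxirane ring → C3 aldehyde, O9 acetate, Z-diene → ten-membered ring.
- Stereochemistry: C8/C9 from a reagent-controlled syn-alkoxyallylboration; C7 from C8 and C6 from C7 in the key step; C4/C5 and the side-chain oxirane from two Sharpless epoxidations (D- and L-tartrate); both ring alkenes cis from a Z-selective olefination and from ring size.

Key step: step 6

Remark: atom numbers are germacrane numbers (ring C1–C10, lactone C11–C13 with C12 the carbonyl, ester carbon C14, methyl C15).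
Remark: the acyl group on O8 is read from the SMILES as (2R,3S)-2,3-dimethyloxirane-2-carbonyl, the oxirane of tiglic acid with cis methyl groups, and is made as such; 2, 10 and 25 are taken as purchasable.

**Route**

Step 1
Reactants: 1 3-(trimethylsilyl)prop-2-ynal; 2 3-(methoxymethoxy)prop-1-ene
Product: 7 (3S,4S)-4-(methoxymethoxy)hex-5-en-1-yn-3-ol, via lithiated allyl ether 3 (not isolated), via allylborane 4 (not isolated), via borinate 5 (not isolated), via silylalkynol 6 (not isolated)
Conditions: 2, s-BuLi, THF, −78 °C; (+)-B-methoxydiisopinocampheylborane; BF3·OEt2; 1, −78 °C; then 3 M NaOH, 30% H2O2, MeOH, 0 °C to rt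
Reagents that add atoms: none
Why: Brown alkoxyallylboration, in which the Z γ-alkoxyallylborane reacts through a chair transition state to set the syn C8/C9 pair, the isopinocampheyl groups of the (−)-α-pinene series select the aldehyde face that should give the (3S,4S) isomer, and the basic peroxide work-up in methanol also cleaves the alkynyl C–Si bond.

Step 2
Reactants: 7 (3S,4S)-4-(methoxymethoxy)hex-5-en-1-yn-3-ol
Product: 8 methyl (3S,4S)-3-hydroxy-4-(methoxymethoxy)-2-methylidenehex-5-enoate
Conditions: Pd(OAc)2 (2 mol %), 2-(diphenylphosphino)pyridine, MsOH (cat.), CO (10 bar), MeOH, 40 °C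
Reagents that add atoms: carbon monoxide, [C-]#[O+]; methanol, CO
Why: Markovnikov hydromethoxycarbonylation of a terminal alkyne by a cationic palladium hydride places the ester on the internal carbon and should give the 2-substituted acrylate directly, while the monosubstituted alkene reacts far more slowly and the acetal tolerates the catalytic acid.

Step 3
Reactants: 8 methyl (3S,4S)-3-hydroxy-4-(methoxymethoxy)-2-methylidenehex-5-enoate
Product: 9 methyl (3S,4S)-3-[(tert-butyldimethylsilyl)oxy]-4-(methoxymethoxy)-2-methylidenehex-5-enoate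
Conditions: TBSCl, imidazole, DMF, rt
Reagents that add atoms: tert-butyldimethylsilyl chloride, CC(C)(C)[Si](C)(C)Cl
Why: Standard silylation of the secondary allylic alcohol, which masks O9 as a group that does not ionise under zerovalent palladium and keeps it apart from O8 in the later acylation.

Step 4
Reactants: 10 (2E)-3-iodo-2-methylprop-2-en-1-ol
Product: 11 tert-butyl{[(2E)-3-iodo-2-methylprop-2-en-1-yl]oxy}dimethylsilane
Conditions: TBSCl, imidazole, CH2Cl2, 0 °C to rt
Reagents that add atoms: tert-butyldimethylsilyl chloride, CC(C)(C)[Si](C)(C)Cl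
Why: Standard silylation of the primary alcohol, which leaves the E vinyl iodide untouched.

Step 5
Reactants: 9 methyl (3S,4S)-3-[(tert-butyldimethylsilyl)oxy]-4-(methoxymethoxy)-2-methylidenehex-5-enoate; 11 tert-butyl{[(2E)-3-iodo-2-methylprop-2-en-1-yl]oxy}dimethylsilane
Product: 12 methyl (3S,4S,5E,7E)-3,9-bis[(tert-butyldimethylsilyl)oxy]-4-(methoxymethoxy)-8-methyl-2-methylidenenona-5,7-dienoate
Conditions: Pd(OAc)2 (10 mol %), n-Bu4NCl, K2CO3, DMF, 60 °C
Reagents that add atoms: none
Why: Heck reaction under phosphine-free Jeffery conditions, in which the alkenylpalladium species adds to the CH2 end of the monosubstituted alkene and β-hydride elimination should give the conjugated (E,E)-diene with retention of the iodide geometry, the 1,1-disubstituted acrylate being much less reactive.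

Step 6
Reactants: 12 methyl (3S,4S,5E,7E)-3,9-bis[(tert-butyldimethylsilyl)oxy]-4-(methoxymethoxy)-8-methyl-2-methylidenenona-5,7-dienoate; 13 2-bromoprop-2-enoic acid
Product: 14 methyl (3S,4S)-3-[(tert-butyldimethylsilyl)oxy]-4-[(2R,3S)-2-{(1E)-3-[(tert-butyldimethylsilyl)oxy]-2-methylprop-1-en-1-yl}-4-methylidene-5-oxooxolan-3-yl]-4-(methoxymethoxy)-2-methylidenebutanoate
Conditions: Pd(OAc)2 (10 mol %), tri(2-furyl)phosphine (20 mol %), K2CO3, n-Bu4NCl, BHT (cat.), DMF, 60 °C, slow addition of 13 (2 equiv)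
Reagents that add atoms: none
Why: Zerovalent palladium inserts into the C–Br bond of the 2-bromoacrylate, the alkenylpalladium species adds syn across C6=C7 with C–C bond formation at C7 (the only diene terminus that is not fully substituted), and the resulting π-allyl palladium on C4–C6 is closed by the carboxylate at C6. The closest known reaction type is the Larock heteroannulation of 1,3-dienes by organic halides that carry a carboxylic acid or another nucleophile (Heck insertion followed by Tsuji–Trost-type closure). The lactone ring closes 5-exo at the proximal allyl terminus C6, whereas attack at C4 would be a seven-membered closure onto a fully substituted carbon. C7 is set by C8: with the C8–O bond in the inside position the C9 chain shields one alkene face, so the metal should add anti to it and give the 1,2-anti relation of C7–C11 and C8–O; C6 is set by C7, because the syn insertion holds the carboxylate on the palladium face and delivery with retention amounts to syn addition across the E alkene, which gives the trans lactone, also the more stable isomer if the allylic C6–O bond ionises reversibly. The step needs selectivity for the diene over the C10 acrylate; the reagent and the product are themselves 1,1-disubstituted acrylates that the reaction type must tolerate, and the C10 acrylate is more hindered than either, while the E geometry of C4=C5 is kept because the allyl unit cannot isomerise through its fully substituted C4 end.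

Step 7
Reactants: 14 (the methoxymethyl ether lactone)
Product: 15 methyl (3S,4S)-3-[(tert-butyldimethylsilyl)oxy]-4-[(2R,3R)-2-{(1E)-3-[(tert-butyldimethylsilyl)oxy]-2-methylprop-1-en-1-yl}-4-methylidene-5-oxooxolan-3-yl]-4-hydroxy-2-methylidenebutanoate
Conditions: Me2BBr, CH2Cl2, −78 °C; then aq. NaHCO3
Reagents that add atoms: none
Why: Low-temperature Lewis acid cleavage of the methoxymethyl acetal with a bromoborane, a method that spares silyl ethers, esters and lactones and leaves the C8–O bond and its configuration untouched.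

Step 8
Reactants: 16 (2E)-2-methylbut-2-en-1-ol
Product: 17 [(2S,3S)-2,3-dimethyloxiran-2-yl]methanol
Conditions: Ti(OiPr)4 (cat.), L-(+)-diethyl tartrate, t-BuOOH, 4 Å molecular sieves, CH2Cl2, −20 °C
Reagents that add atoms: tert-butyl hydroperoxide, CC(C)(C)OO
Why: Sharpless asymmetric epoxidation of an E trisubstituted allylic alcohol, in which the L-(+)-tartrate complex delivers oxygen to the face that should give the (2S,3S)-epoxy alcohol.

Step 9
Reactants: 17 [(2S,3S)-2,3-dimethyloxiran-2-yl]methanol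
Product: 18 (2R,3S)-2,3-dimethyloxirane-2-carboxylic acid
Conditions: TEMPO (cat.), PhI(OAc)2, MeCN/H2O, rt
Reagents that add atoms: water, O
Why: Oxoammonium oxidation in aqueous acetonitrile takes the primary alcohol through the aldehyde hydrate to the acid without opening the oxirane, and the C2 descriptor changes to R only through the priority rules.

Step 10
Reactants: 15 (the C8 alcohol); 18 (2R,3S)-2,3-dimethyloxirane-2-carboxylic acid
Product: 20 methyl (3S,4S)-3-[(tert-butyldimethylsilyl)oxy]-4-[(2R,3S)-2-{(1E)-3-[(tert-butyldimethylsilyl)oxy]-2-methylprop-1-en-1-yl}-4-methylidene-5-oxooxolan-3-yl]-4-{[(2R,3S)-2,3-dimethyloxirane-2-carbonyl]oxy}-2-methylidenebutanoate, via mixed anhydride 19 (not isolated)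
Conditions: 18, 2,4,6-trichlorobenzoyl chloride, Et3N, THF, rt; then 15, DMAP, toluene, rt to 40 °C
Reagents that add atoms: none
Why: Yamaguchi esterification through the mixed anhydride is the standard way to join an α-quaternary acid to a hindered secondary alcohol, and O8 is the only free hydroxyl.

Step 11
Reactants: 20 (the bis-silyl ether)
Product: 21 methyl (3S,4S)-4-{[(2R,3S)-2,3-dimethyloxirane-2-carbonyl]oxy}-3-hydroxy-4-{(2R,3S)-2-[(1E)-3-hydroxy-2-methylprop-1-en-1-yl]-4-methylidene-5-oxooxolan-3-yl}-2-methylidenebutanoate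
Conditions: HF·pyridine, pyridine, THF, 0 °C to rt
Reagents that add atoms: none
Why: Buffered fluoride cleavage of both silyl ethers, done before any acid-sensitive ring oxirane exists and under non-basic conditions that should not move the O8 acyl group to O9.

Step 12
Reactants: 21 (the allylic alcohol diol)
Product: 22 methyl (3S,4S)-4-{[(2R,3S)-2,3-dimethyloxirane-2-carbonyl]oxy}-3-hydroxy-4-{(2S,3R)-2-[(2R,3R)-3-(hydroxymethyl)-3-methyloxiran-2-yl]-4-methylidene-5-oxooxolan-3-yl}-2-methylidenebutanoate
Conditions: Ti(OiPr)4, D-(−)-diethyl tartrate, t-BuOOH, 4 Å molecular sieves, CH2Cl2, −20 °C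
Reagents that add atoms: tert-butyl hydroperoxide, CC(C)(C)OO
Why: Sharpless asymmetric epoxidation directed by the C3 hydroxyl, in which the D-(−)-tartrate complex should deliver oxygen to the face of the E C4=C5 bond that gives the (4R,5R) oxirane under reagent control, the two electron-poor methylene groups being inert to this oxidant.

Step 13
Reactants: 22 (the epoxy diol)
Product: 23 methyl (3S,4S)-4-{[(2R,3S)-2,3-dimethyloxirane-2-carbonyl]oxy}-4-{(2S,3R)-2-[(2R,3S)-3-formyl-3-methyloxiran-2-yl]-4-methylidene-5-oxooxolan-3-yl}-3-hydroxy-2-methylidenebutanoate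
Conditions: TEMPO (cat.), PhI(OAc)2, CH2Cl2, rt
Reagents that add atoms: none
Why: Oxoammonium oxidation is selective for the primary alcohol over the hindered secondary C9 alcohol, and the aldehyde formed has a fully substituted α-carbon (C4) and cannot epimerise.

Step 14
Reactants: 23 (the epoxy aldehyde alcohol)
Product: 24 methyl (3S,4S)-3-(acetyloxy)-4-{[(2R,3S)-2,3-dimethyloxirane-2-carbonyl]oxy}-4-{(2S,3R)-2-[(2R,3S)-3-formyl-3-methyloxiran-2-yl]-4-methylidene-5-oxooxolan-3-yl}-2-methylidenebutanoate
Conditions: Ac2O, pyridine, DMAP (cat.), CH2Cl2, 0 °C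
Reagents that add atoms: acetic anhydride, CC(=O)OC(C)=O
Why: Standard acetylation of the one remaining hydroxyl, placed after every palladium step because the product is an allylic acetate of the Morita–Baylis–Hillman type.

Step 15
Reactants: 24 (the epoxy aldehyde acetate); 25 allyl(diphenyl)phosphine
Product: 28 methyl (3S,4S)-3-(acetyloxy)-4-[(2S,3R)-2-{(2R,3R)-3-[(1Z)-buta-1,3-dien-1-yl]-3-methyloxiran-2-yl}-4-methylidene-5-oxooxolan-3-yl]-4-{[(2R,3S)-2,3-dimethyloxirane-2-carbonyl]oxy}-2-methylidenebutanoate, via titanium allyl reagent 26 (not isolated), via oxido phosphine adduct 27 (not isolated)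
Conditions: 25, t-BuLi, THF, −78 °C; Ti(OiPr)4; 24, −78 °C to 0 °C; then MeI, rt
Reagents that add atoms: none
Why: Z-selective terminal 1,3-diene synthesis from an aldehyde, in which the titanated allylphosphine adds through its α-carbon to give the erythro β-oxido phosphine and P-methylation triggers a Wittig-type syn elimination to the Z alkene, the titanium reagent being selective for the aldehyde over esters, lactone and oxiranes.

Step 16
Reactants: 28 (the Z-diene acrylate)
Product: 29 the target, (4R,5R,6S,7R,8S,9S)-9-acetoxy-8-{[(2R,3S)-2,3-dimethyloxirane-2-carbonyl]oxy}-4,5-epoxy-14-methoxy-14-oxogermacra-1(10),2,11(13)-trien-6,12-olide with both ring alkenes cis in the ring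
Conditions: second-generation Hoveyda–Grubbs catalyst (20 mol %), 1,4-benzoquinone, toluene (0.5 mM), 80 °C
Reagents that add atoms: none
Why: Ring-closing metathesis between the terminal alkene of the diene and the 1,1-disubstituted acrylate closes the ten-membered ring, and the new trisubstituted C10=C1 bond should form cis in the ring because a ring of this size that already holds the Z C2=C3 bond cannot accommodate a trans alkene next to it.

**Compound list**

1 | 3-(trimethylsilyl)prop-2-ynal | C[Si](C)(C)C#CC=O | starting material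
2 | 3-(methoxymethoxy)prop-1-ene | C=CCOCOC | starting material
3 | (Z)-[3-(methoxymethoxy)allyl]lithium | [Li]C/C=C\OCOC | intermediate
4 | [(Z)-3-(methoxymethoxy)allyl]bis(isopinocampheyl)borane, isopinocampheyl groups of the (−)-α-pinene series | COCO/C=C\CB([C@H]1C[C@H]2C[C@@H]([C@@H]1C)C2(C)C)[C@H]1C[C@H]2C[C@@H]([C@@H]1C)C2(C)C | intermediate
5 | bis(isopinocampheyl)borinate ester of 6 | C=C[C@H](OCOC)[C@@H](OB([C@H]1C[C@H]2C[C@@H]([C@@H]1C)C2(C)C)[C@H]1C[C@H]2C[C@@H]([C@@H]1C)C2(C)C)C#C[Si](C)(C)C | intermediate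
6 | (3S,4S)-4-(methoxymethoxy)-1-(trimethylsilyl)hex-5-en-1-yn-3-ol | C=C[C@H](OCOC)[C@@H](O)C#C[Si](C)(C)C | intermediate
7 | (3S,4S)-4-(methoxymethoxy)hex-5-en-1-yn-3-ol | C=C[C@H](OCOC)[C@@H](O)C#C | intermediate
8 | methyl (3S,4S)-3-hydroxy-4-(methoxymethoxy)-2-methylidenehex-5-enoate | C=C[C@H](OCOC)[C@@H](O)C(=C)C(=O)OC | intermediate
9 | methyl (3S,4S)-3-[(tert-butyldimethylsilyl)oxy]-4-(methoxymethoxy)-2-methylidenehex-5-enoate | C=C[C@H](OCOC)[C@@H](O[Si](C)(C)C(C)(C)C)C(=C)C(=O)OC | intermediate
10 | (2E)-3-iodo-2-methylprop-2-en-1-ol | OC/C(C)=C/I | starting material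
11 | tert-butyl{[(2E)-3-iodo-2-methylprop-2-en-1-yl]oxy}dimethylsilane | CC(C)(C)[Si](C)(C)OC/C(C)=C/I | intermediate
12 | methyl (3S,4S,5E,7E)-3,9-bis[(tert-butyldimethylsilyl)oxy]-4-(methoxymethoxy)-8-methyl-2-methylidenenona-5,7-dienoate | CC(C)(C)[Si](C)(C)OC/C(C)=C/C=C/[C@H](OCOC)[C@@H](O[Si](C)(C)C(C)(C)C)C(=C)C(=O)OC | intermediate
13 | 2-bromoprop-2-enoic acid | OC(=O)C(Br)=C | starting material
14 | methyl (3S,4S)-3-[(tert-butyldimethylsilyl)oxy]-4-[(2R,3S)-2-{(1E)-3-[(tert-butyldimethylsilyl)oxy]-2-methylprop-1-en-1-yl}-4-methylidene-5-oxooxolan-3-yl]-4-(methoxymethoxy)-2-methylidenebutanoate (trans lactone) | C=C1C(=O)O[C@H](/C=C(\C)CO[Si](C)(C)C(C)(C)C)[C@H]1[C@H](OCOC)[C@@H](O[Si](C)(C)C(C)(C)C)C(=C)C(=O)OC | intermediate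
15 | methyl (3S,4S)-3-[(tert-butyldimethylsilyl)oxy]-4-[(2R,3R)-2-{(1E)-3-[(tert-butyldimethylsilyl)oxy]-2-methylprop-1-en-1-yl}-4-methylidene-5-oxooxolan-3-yl]-4-hydroxy-2-methylidenebutanoate | C=C1C(=O)O[C@H](/C=C(\C)CO[Si](C)(C)C(C)(C)C)[C@H]1[C@H](O)[C@@H](O[Si](C)(C)C(C)(C)C)C(=C)C(=O)OC | intermediate
16 | (2E)-2-methylbut-2-en-1-ol | C/C=C(\C)CO | starting material
17 | [(2S,3S)-2,3-dimethyloxiran-2-yl]methanol | OC[C@]1(C)O[C@H]1C | intermediate
18 | (2R,3S)-2,3-dimethyloxirane-2-carboxylic acid | OC(=O)[C@]1(C)O[C@H]1C | intermediate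
19 | (2R,3S)-2,3-dimethyloxirane-2-carboxylic 2,4,6-trichlorobenzoic anhydride | O=C(OC(=O)[C@]1(C)O[C@H]1C)c1c(Cl)cc(Cl)cc1Cl | intermediate
20 | methyl (3S,4S)-3-[(tert-butyldimethylsilyl)oxy]-4-[(2R,3S)-2-{(1E)-3-[(tert-butyldimethylsilyl)oxy]-2-methylprop-1-en-1-yl}-4-methylidene-5-oxooxolan-3-yl]-4-{[(2R,3S)-2,3-dimethyloxirane-2-carbonyl]oxy}-2-methylidenebutanoate | C=C1C(=O)O[C@H](/C=C(\C)CO[Si](C)(C)C(C)(C)C)[C@H]1[C@H](OC(=O)[C@]1(C)O[C@H]1C)[C@@H](O[Si](C)(C)C(C)(C)C)C(=C)C(=O)OC | intermediate
21 | methyl (3S,4S)-4-{[(2R,3S)-2,3-dimethyloxirane-2-carbonyl]oxy}-3-hydroxy-4-{(2R,3S)-2-[(1E)-3-hydroxy-2-methylprop-1-en-1-yl]-4-methylidene-5-oxooxolan-3-yl}-2-methylidenebutanoate | C=C1C(=O)O[C@H](/C=C(\C)CO)[C@H]1[C@H](OC(=O)[C@]1(C)O[C@H]1C)[C@@H](O)C(=C)C(=O)OC | intermediate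
22 | methyl (3S,4S)-4-{[(2R,3S)-2,3-dimethyloxirane-2-carbonyl]oxy}-3-hydroxy-4-{(2S,3R)-2-[(2R,3R)-3-(hydroxymethyl)-3-methyloxiran-2-yl]-4-methylidene-5-oxooxolan-3-yl}-2-methylidenebutanoate | C=C1C(=O)O[C@H]([C@H]2O[C@]2(C)CO)[C@H]1[C@H](OC(=O)[C@]1(C)O[C@H]1C)[C@@H](O)C(=C)C(=O)OC | intermediate
23 | methyl (3S,4S)-4-{[(2R,3S)-2,3-dimethyloxirane-2-carbonyl]oxy}-4-{(2S,3R)-2-[(2R,3S)-3-formyl-3-methyloxiran-2-yl]-4-methylidene-5-oxooxolan-3-yl}-3-hydroxy-2-methylidenebutanoate | C=C1C(=O)O[C@H]([C@H]2O[C@]2(C)C=O)[C@H]1[C@H](OC(=O)[C@]1(C)O[C@H]1C)[C@@H](O)C(=C)C(=O)OC | intermediate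
24 | methyl (3S,4S)-3-(acetyloxy)-4-{[(2R,3S)-2,3-dimethyloxirane-2-carbonyl]oxy}-4-{(2S,3R)-2-[(2R,3S)-3-formyl-3-methyloxiran-2-yl]-4-methylidene-5-oxooxolan-3-yl}-2-methylidenebutanoate | C=C1C(=O)O[C@H]([C@H]2O[C@]2(C)C=O)[C@H]1[C@H](OC(=O)[C@]1(C)O[C@H]1C)[C@@H](OC(C)=O)C(=C)C(=O)OC | intermediate
25 | allyl(diphenyl)phosphine | C=CCP(c1ccccc1)c1ccccc1 | starting material
26 | lithium [(2E)-3-(diphenylphosphanyl)prop-2-en-1-yl]tetrakis(propan-2-olato)titanate | [Li+].CC(C)O[Ti-](OC(C)C)(OC(C)C)(OC(C)C)C/C=C/P(c1ccccc1)c1ccccc1 | intermediate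
27 | erythro β-oxido phosphine adduct of 24 at C3, drawn as its titanium tris(propan-2-olate); the two new centres (C3, C2) are transient and left unassigned | C=C1C(=O)O[C@H]([C@H]2O[C@]2(C)C(O[Ti](OC(C)C)(OC(C)C)OC(C)C)C(C=C)P(c2ccccc2)c2ccccc2)[C@H]1[C@H](OC(=O)[C@]1(C)O[C@H]1C)[C@@H](OC(C)=O)C(=C)C(=O)OC | intermediate
28 | methyl (3S,4S)-3-(acetyloxy)-4-[(2S,3R)-2-{(2R,3R)-3-[(1Z)-buta-1,3-dien-1-yl]-3-methyloxiran-2-yl}-4-methylidene-5-oxooxolan-3-yl]-4-{[(2R,3S)-2,3-dimethyloxirane-2-carbonyl]oxy}-2-methylidenebutanoate | C=C1C(=O)O[C@H]([C@H]2O[C@]2(C)/C=C\C=C)[C@H]1[C@H](OC(=O)[C@]1(C)O[C@H]1C)[C@@H](OC(C)=O)C(=C)C(=O)OC | intermediate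
29 | (4R,5R,6S,7R,8S,9S)-9-acetoxy-8-{[(2R,3S)-2,3-dimethyloxirane-2-carbonyl]oxy}-4,5-epoxy-14-methoxy-14-oxogermacra-1(10),2,11(13)-trien-6,12-olide (1(10)E,2Z by the sequence rule, both cis in the ring) | C=C1C(=O)O[C@H]2[C@H]1[C@H](OC(=O)[C@]1(C)O[C@H]1C)[C@@H](OC(C)=O)/C(C(=O)OC)=C\C=C/[C@@]1(C)O[C@H]21 | target

**Step count and risks**

Total steps: 16. Longest linear sequence: 13 (steps 1, 2, 3, 5, 6, 7, 10, 11, 12, 13, 14, 15, 16).

Step 6 (key step). What may go wrong: insertion of the alkenylpalladium species on the wrong face of C6=C7 or into the C10 acrylate, β-hydride elimination to a triene before the carboxylate closes, outer-sphere closure to the cis lactone, or polymerisation of the bromoacrylate.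

Step 16. What may go wrong: oligomerisation at the concentration needed, attack of the ruthenium carbene on the internal alkene of the diene with loss of butadiene and ring contraction, or failure of the hindered acrylate to engage the stabilised vinylcarbene. The fallback closes the ring before the diene exists. It sets out from 24: allylation with allylboronic acid pinacol ester (CH2Cl2, rt) would give the homoallylic alcohol F2 (C3 epimers). Ring-closing metathesis of its plain terminal alkene with the acrylate would give the ten-membered ring alcohol F3. Mesylation (MsCl, Et3N) to the mesylate F4 and elimination with DBU, where C2–H is activated through the C1=C10 ester, would introduce the C2=C3 bond within the ring and come back at 29.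

Step 15. What may go wrong: erosion of Z selectivity at the elimination stage, or attack of the phosphine–titanium reagent on the allylic acetate or the methylene lactone. The fallback makes the Z alkene by a non-stabilised Wittig reaction and unveils the terminal alkene afterwards. It sets out from 24: reaction with the ylide from [3-(phenylselanyl)propyl]triphenylphosphonium bromide (NaHMDS, THF, −78 °C) would give the Z-alkenyl selenide F1. Oxidation (H2O2, pyridine, CH2Cl2) and selenoxide syn elimination would give the diene and come back at 28.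

Further compounds
F1 | step 15 | methyl (3S,4S)-3-(acetyloxy)-4-{[(2R,3S)-2,3-dimethyloxirane-2-carbonyl]oxy}-4-[(2S,3R)-2-{(2R,3R)-3-methyl-3-[(1Z)-4-(phenylselanyl)but-1-en-1-yl]oxiran-2-yl}-4-methylidene-5-oxooxolan-3-yl]-2-methylidenebutanoate | C=C1C(=O)O[C@H]([C@H]2O[C@]2(C)/C=C\CC[Se]c2ccccc2)[C@H]1[C@H](OC(=O)[C@]1(C)O[C@H]1C)[C@@H](OC(C)=O)C(=C)C(=O)OC
F2 | step 16 | homoallylic alcohol from allylation of 24 at C3 (C3 epimers) | C=C1C(=O)O[C@H]([C@H]2O[C@]2(C)C(O)CC=C)[C@H]1[C@H](OC(=O)[C@]1(C)O[C@H]1C)[C@@H](OC(C)=O)C(=C)C(=O)OC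
F3 | step 16 | 2,3-dihydro-3-hydroxy analogue of 29 (ten-membered ring, C1=C10 in place, C3 epimers) | C=C1C(=O)O[C@H]2[C@H]1[C@H](OC(=O)[C@]1(C)O[C@H]1C)[C@@H](OC(C)=O)/C(C(=O)OC)=C\CC(O)[C@@]1(C)O[C@H]21
F4 | step 16 | C3 methanesulfonate of F3 | C=C1C(=O)O[C@H]2[C@H]1[C@H](OC(=O)[C@]1(C)O[C@H]1C)[C@@H](OC(C)=O)/C(C(=O)OC)=C\CC(OS(C)(=O)=O)[C@@]1(C)O[C@H]21
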